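**Plan**

1. Sesquiterpene numbering is used: the cyclohexane is C5–C10, C6 carries the lactone oxygen, C7 the methylene-lactone carbon C11, C8 the ester. The vinyl group on quaternary C10 and the 3-hydroxyprop-1-en-2-yl group on the adjacent C5 are trans and form a hexa-1,5-diene (C2=C1–C10–C5–C4=C3) whose central bond is the ring bond C5–C10. This is the retron of a Cope rearrangement, the link by which elemanolides are presumed to arise from germacranolides.
2. Cuts, in order: acyl C–O at C8; C5–C10 (retro-Cope, which rejoins C2–C3 to the E,E-cyclodeca-1(10),4-diene lactone); C6–C7 plus the lactone C–O (intramolecular 2-(alkoxycarbonyl)allylation); C7–C11 (Morita–Baylis–Hillman); C3–C4 (ynoate carbocupration); C1–C2 and C10–CH3 (carboalumination, oxirane opening); C9–C10 (epoxide alkynylation).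
3. Forward: the chain C7→C6 is built linearly, the ten-membered carbocycle and the lactone close together, the cyclohexane then arises by ring contraction, and the ester is attached last.
4. Stereochemistry: C8 from (R)-glycidol; C6 and C7 in the macrocyclisation under control of C8; C5 and C10 from the chair transition state of the sigmatropic shift; the acyl stereocentre from the (R)-Roche ester; both trisubstituted alkene geometries from syn-carbometalations.

Key step: step 13

Remark: PMB = 4-methoxybenzyl, TBS = tert-butyldimethylsilyl; the acetal carbon in 7, 8 and 12–15 and the carbinol carbon in 18 and 19 form as epimer mixtures that are carried on, because both centres are destroyed later (steps 8 and 11).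

**Route**

Step 1
Reactants: 1 (R)-glycidol
Product: 2 (S)-2-{[(4-methoxybenzyl)oxy]methyl}oxirane
Conditions: NaH, PMBCl, Bu4NI (cat.), DMF, 0 °C to rt
Reagents that add atoms: 4-methoxybenzyl chloride, COc1ccc(CCl)cc1
Why: Williamson etherification of the primary alkoxide leaves the stereocentre untouched (a Payne shift of the glycidol alkoxide is degenerate and returns the same enantiomer); the descriptor changes from R to S only through the priority rules.

Step 2
Reactants: 2 (S)-2-{[(4-methoxybenzyl)oxy]methyl}oxirane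
Product: 3 (S)-1-[(4-methoxybenzyl)oxy]pent-4-yn-2-ol
Conditions: LiC≡CH·H2NCH2CH2NH2, DMSO, rt; H2O
Reagents that add atoms: lithium acetylide ethylenediamine complex, [Li]C#C.NCCN
Why: Epoxide alkynylation by SN2 attack at the unsubstituted epoxide carbon gives the homopropargylic alcohol without touching the carbinol centre (future C8).

Step 3
Reactants: 3 (S)-1-[(4-methoxybenzyl)oxy]pent-4-yn-2-ol
Product: 6 (3E,6S)-7-[(4-methoxybenzyl)oxy]-4-methylhept-3-ene-1,6-diol, via alkenyl dimethylalane 4 (not isolated), via lithium alkenylalanate 5 (not isolated)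
Conditions: Me3Al (3 equiv), Cp2ZrCl2 (0.25 equiv), CH2Cl2, 0 °C to rt; evaporate; n-BuLi, THF/hexane, −78 to 0 °C; ethylene oxide, −78 °C to rt; aq. potassium sodium tartrate
Reagents that add atoms: trimethylaluminium, C[Al](C)C; ethylene oxide, C1CO1
Why: Negishi carboalumination adds methyl and aluminium syn across the terminal alkyne (methyl to the internal carbon), and the derived alkenylalanate opens ethylene oxide with retention, which fixes the E-trisubstituted alkene C1=C10; keeping the mixture at or below room temperature avoids chelation-driven isomerisation of the alkenylalane.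

Step 4
Reactants: 6 (3E,6S)-7-[(4-methoxybenzyl)oxy]-4-methylhept-3-ene-1,6-diol
Product: 7 (3E)-5-[(4S)-2-(4-methoxyphenyl)-1,3-dioxolan-4-yl]-4-methylpent-3-en-1-ol
Conditions: DDQ (1.1 equiv), 4 Å molecular sieves, CH2Cl2, −10 to 0 °C
Reagents that add atoms: none
Why: Oxidative acetalisation, in which DDQ converts the PMB ether into its oxocarbenium ion under anhydrous conditions and the neighbouring secondary hydroxyl traps it as the five-membered 4-methoxybenzylidene acetal; the remote primary hydroxyl cannot reach.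

Step 5
Reactants: 7 (3E)-5-[(4S)-2-(4-methoxyphenyl)-1,3-dioxolan-4-yl]-4-methylpent-3-en-1-ol
Product: 8 (4S)-4-[(2E)-5-iodo-2-methylpent-2-en-1-yl]-2-(4-methoxyphenyl)-1,3-dioxolane
Conditions: I2, PPh3, imidazole, CH2Cl2, 0 °C
Reagents that add atoms: iodine, II
Why: Appel-type iodination of the primary alcohol through the alkoxyphosphonium salt; the imidazole buffer protects the acetal.

Step 6
Reactants: 9 tert-butyldimethyl(prop-2-yn-1-yloxy)silane
Product: 11 methyl 4-[(tert-butyldimethylsilyl)oxy]but-2-ynoate, via lithium acetylide 10 (not isolated)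
Conditions: n-BuLi, THF, −78 °C; ClCO2Me, −78 to 0 °C
Reagents that add atoms: methyl chloroformate, COC(=O)Cl
Why: Deprotonation of the terminal alkyne and C-acylation of the lithium acetylide with a chloroformate is the standard route to 2-alkynoates.

Step 7
Reactants: 8 (4S)-4-[(2E)-5-iodo-2-methylpent-2-en-1-yl]-2-(4-methoxyphenyl)-1,3-dioxolane; 11 methyl 4-[(tert-butyldimethylsilyl)oxy]but-2-ynoate
Product: 15 methyl (2Z,6E)-3-{[(tert-butyldimethylsilyl)oxy]methyl}-8-[(4S)-2-(4-methoxyphenyl)-1,3-dioxolan-4-yl]-7-methylocta-2,6-dienoate, via alkyllithium 12 (not isolated), via alkylcopper 13 (not isolated), via alkenylcopper adduct 14 (not isolated)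
Conditions: t-BuLi (2.1 equiv), Et2O, −78 °C; CuI (1.05 equiv), THF, −40 °C; 11, −78 °C; MeOH then aq. NH4Cl at −78 °C
Reagents that add atoms: none
Why: Iodine–lithium exchange, transmetalation to the alkylcopper and syn-carbocupration of the ynoate, followed by cold protonation of the alkenylcopper with retention, place the new chain trans to the ester, so that C15 (CH2OTBS) and C6 (CO2Me) are cis on C4=C5.

Step 8
Reactants: 15 methyl (2Z,6E)-3-{[(tert-butyldimethylsilyl)oxy]methyl}-8-[(4S)-2-(4-methoxyphenyl)-1,3-dioxolan-4-yl]-7-methylocta-2,6-dienoate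
Product: 16 (2Z,6E,9S)-3-{[(tert-butyldimethylsilyl)oxy]methyl}-9-[(4-methoxybenzyl)oxy]-7-methyldeca-2,6-diene-1,10-diol
Conditions: i-Bu2AlH (6 equiv), CH2Cl2, −78 to 0 °C; aq. potassium sodium tartrate
Reagents that add atoms: none
Why: i-Bu2AlH reduces the enoate to the allylic alcohol and, in the same operation, opens the 4-methoxybenzylidene acetal reductively; aluminium binds the less hindered primary oxygen, that C–O bond breaks, and the PMB group stays on the secondary C8 oxygen.

Step 9
Reactants: 16 (2Z,6E,9S)-3-{[(tert-butyldimethylsilyl)oxy]methyl}-9-[(4-methoxybenzyl)oxy]-7-methyldeca-2,6-diene-1,10-diol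
Product: 17 (2Z,6E,9S)-3-{[(tert-butyldimethylsilyl)oxy]methyl}-9-[(4-methoxybenzyl)oxy]-7-methyldeca-2,6-dienedial
Conditions: Dess–Martin periodinane (2.6 equiv), NaHCO3, CH2Cl2, 0 °C to rt
Reagents that add atoms: none
Why: Dess–Martin oxidation of both primary alcohols under buffered, non-enolising conditions should preserve the enal geometry and the α-alkoxy stereocentre.

Step 10
Reactants: 17 (2Z,6E,9S)-3-{[(tert-butyldimethylsilyl)oxy]methyl}-9-[(4-methoxybenzyl)oxy]-7-methyldeca-2,6-dienedial
Product: 18 methyl (4S,6E,10Z)-10-{[(tert-butyldimethylsilyl)oxy]methyl}-3-hydroxy-4-[(4-methoxybenzyl)oxy]-6-methyl-2-methylidene-12-oxododeca-6,10-dienoate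
Conditions: methyl acrylate (excess, neat), DABCO (1 equiv), rt
Reagents that add atoms: methyl acrylate, C=CC(=O)OC
Why: Morita–Baylis–Hillman reaction, chemoselective because the α-alkoxy aldehyde is far more electrophilic than the β,β-disubstituted enal, which is a poor partner for the zwitterionic enolate; the new carbinol centre becomes sp2 in the next step.

Step 11
Reactants: 18 methyl (4S,6E,10Z)-10-{[(tert-butyldimethylsilyl)oxy]methyl}-3-hydroxy-4-[(4-methoxybenzyl)oxy]-6-methyl-2-methylidene-12-oxododeca-6,10-dienoate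
Product: 20 methyl (2Z,4S,6E,10Z)-2-(bromomethyl)-10-{[(tert-butyldimethylsilyl)oxy]methyl}-4-[(4-methoxybenzyl)oxy]-6-methyl-12-oxododeca-2,6,10-trienoate, via alkoxysulfonium bromide 19 (not isolated)
Conditions: NBS, Me2S, CH2Cl2, −20 °C; then 18, −20 to 0 °C
Reagents that add atoms: N-bromosuccinimide, BrN1C(=O)CCC1=O
Why: Corey–Kim-type activation of the allylic alcohol and SN2′ displacement by bromide give the thermodynamically preferred (Z)-2-(bromomethyl)-2-enoate, as is usual for Morita–Baylis–Hillman adducts.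

Step 12
Reactants: 20 methyl (2Z,4S,6E,10Z)-2-(bromomethyl)-10-{[(tert-butyldimethylsilyl)oxy]methyl}-4-[(4-methoxybenzyl)oxy]-6-methyl-12-oxododeca-2,6,10-trienoate
Product: 23 8α-[(4-methoxybenzyl)oxy]-15-[(tert-butyldimethylsilyl)oxy]germacra-1(10)E,4Z,11(13)-trien-6α,12-olide (6R,7R,8S), via allylchromium dichloride 21 (not isolated), via hydroxy ester 22 (not isolated)
Conditions: CrCl2 (8 equiv), THF, rt, slow addition of 20 (final 2 mM)
Reagents that add atoms: none
Why: Intramolecular Nozaki–Hiyama–Kishi (Barbier-type) allylation, in which the 2-(methoxycarbonyl)allylchromium adds through C7 to the C6 aldehyde and the alkoxide lactonises; ten-membered closures of this kind on farnesal-type bromomethyl acrylates give the trans-fused lactone, and the C8 ether should take the pseudo-equatorial position of the crown-like transition state (H7 anti to H8), which sets C7 and C6; an ether, not an ester, is carried at C8 to disfavour 1,4-elimination.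

Step 13
Reactants: 23 8α-[(4-methoxybenzyl)oxy]-15-[(tert-butyldimethylsilyl)oxy]germacra-1(10)E,4Z,11(13)-trien-6α,12-olide (6R,7R,8S)
Product: 24 8α-[(4-methoxybenzyl)oxy]-15-[(tert-butyldimethylsilyl)oxy]elema-1,3,11(13)-trien-6α,12-olide (5R,6R,7R,8S,10S)
Conditions: degassed o-xylene (0.02 M), BHT (0.1 equiv), sealed tube, 190 °C
Reagents that add atoms: none
Why: Thermal Cope rearrangement, a concerted suprafacial [3,3]-sigmatropic shift of the hexa-1,5-diene C10=C1–C2–C3–C4=C5 through a chair-like transition state reached from the crown conformer of the E,E-cyclodecadiene, which breaks C2–C3 and forms C5–C10. The closest known reaction type is the thermal germacranolide-to-elemanolide rearrangement of trans-fused 6,12-olides. The cyclohexane C5–C10 closes by transannular bond formation inside the ten-membered ring, a ring contraction and not an exo or endo cyclisation, the six carbons being contiguous already. C10 (quaternary) and C5 are set together: the two ring-E alkenes in the chair force vinyl and propenyl trans (both equatorial, methyl axial), and the face is fixed by the C6/C7 trans-lactone and the equatorial C8 ether, which allow only the crown conformer with the C10 methyl and C15 on the same side and H5 anti to H6. The step needs chair over boat selectivity, secured by the E,E geometry in the rigid ring, and an equilibrium on the six-ring side, which the release of cyclodecadiene strain into a chair cyclohexane with four equatorial substituents should provide. Any unchanged 23 can be separated and resubjected.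

Step 14
Reactants: 24 8α-[(4-methoxybenzyl)oxy]-15-[(tert-butyldimethylsilyl)oxy]elema-1,3,11(13)-trien-6α,12-olide (5R,6R,7R,8S,10S)
Product: 25 15-[(tert-butyldimethylsilyl)oxy]-8α-hydroxyelema-1,3,11(13)-trien-6α,12-olide
Conditions: DDQ (1.5 equiv), CH2Cl2/pH 7 buffer (10:1), 0 °C to rt
Reagents that add atoms: none
Why: Oxidative PMB cleavage (benzylic hydride abstraction by DDQ, then hydrolysis of the hemiacetal) frees the C8 hydroxyl while the silyl ether, the alkenes and the methylene lactone stay intact.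

Step 15
Reactants: 26 methyl (R)-3-hydroxy-2-methylpropanoate
Product: 27 methyl (R)-3-[(tert-butyldimethylsilyl)oxy]-2-methylpropanoate
Conditions: TBSCl, imidazole, DMF, 0 °C to rt
Reagents that add atoms: tert-butyldimethylsilyl chloride, CC(C)(C)[Si](C)(C)Cl
Why: Standard silylation of the primary alcohol of the Roche ester; the α-stereocentre is not involved.

Step 16
Reactants: 27 methyl (R)-3-[(tert-butyldimethylsilyl)oxy]-2-methylpropanoate
Product: 28 (R)-3-[(tert-butyldimethylsilyl)oxy]-2-methylpropanoic acid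
Conditions: LiOH, THF/H2O, 0 °C; 1 M HCl to pH 4
Reagents that add atoms: lithium hydroxide, [Li+].[OH-]
Why: Saponification at 0 °C; the carboxylate formed resists α-deprotonation, so the stereocentre should be retained.

Step 17
Reactants: 25 15-[(tert-butyldimethylsilyl)oxy]-8α-hydroxyelema-1,3,11(13)-trien-6α,12-olide; 28 (R)-3-[(tert-butyldimethylsilyl)oxy]-2-methylpropanoic acid
Product: 30 15-[(tert-butyldimethylsilyl)oxy]-8α-{[(2R)-3-[(tert-butyldimethylsilyl)oxy]-2-methylpropanoyl]oxy}elema-1,3,11(13)-trien-6α,12-olide, via mixed anhydride 29 (not isolated)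
Conditions: 28, 2,4,6-trichlorobenzoyl chloride, Et3N, THF, rt; then 25, DMAP, toluene, rt
Reagents that add atoms: none
Why: Yamaguchi esterification, in which DMAP transfers the aliphatic acyl group of the mixed anhydride to the equatorial secondary C8 hydroxyl; C15 is silylated, so only C8 can react.

Step 18
Reactants: 30 15-[(tert-butyldimethylsilyl)oxy]-8α-{[(2R)-3-[(tert-butyldimethylsilyl)oxy]-2-methylpropanoyl]oxy}elema-1,3,11(13)-trien-6α,12-olide
Product: 31 (3aR,4S,6S,7R,7aR)-6-ethenyl-7-(3-hydroxyprop-1-en-2-yl)-6-methyl-3-methylidene-2-oxooctahydro-1-benzofuran-4-yl (2R)-3-hydroxy-2-methylpropanoate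
Conditions: HF·pyridine, THF/pyridine, 0 °C to rt
Reagents that add atoms: none
Why: Fluoride-mediated cleavage of both primary silyl ethers under mildly acidic conditions, which avoid conjugate addition to the methylene lactone and base-induced elimination or epimerisation in the β-hydroxy ester.

**Compound list**

1 | (R)-glycidol | OC[C@@H]1CO1 | starting material
2 | (S)-2-{[(4-methoxybenzyl)oxy]methyl}oxirane | COc1ccc(COC[C@@H]2CO2)cc1 | intermediate
3 | (S)-1-[(4-methoxybenzyl)oxy]pent-4-yn-2-ol | C#CC[C@H](O)COCc1ccc(OC)cc1 | intermediate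
4 | (E)-alkenyl dimethylalane, dimethylaluminium alkoxide at the C8 oxygen | C[Al](C)/C=C(\C)C[C@H](O[Al](C)C)COCc1ccc(OC)cc1 | intermediate
5 | lithium alkenyl(butyl)dimethylalanate | [Li+].CCCC[Al-](C)(C)/C=C(\C)C[C@H](O[Al](C)C)COCc1ccc(OC)cc1 | intermediate
6 | (3E,6S)-7-[(4-methoxybenzyl)oxy]-4-methylhept-3-ene-1,6-diol | OCC/C=C(\C)C[C@H](O)COCc1ccc(OC)cc1 | intermediate
7 | (3E)-5-[(4S)-2-(4-methoxyphenyl)-1,3-dioxolan-4-yl]-4-methylpent-3-en-1-ol | OCC/C=C(\C)C[C@H]1COC(c2ccc(OC)cc2)O1 | intermediate
8 | (4S)-4-[(2E)-5-iodo-2-methylpent-2-en-1-yl]-2-(4-methoxyphenyl)-1,3-dioxolane | ICC/C=C(\C)C[C@H]1COC(c2ccc(OC)cc2)O1 | intermediate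
9 | tert-butyldimethyl(prop-2-yn-1-yloxy)silane | C#CCO[Si](C)(C)C(C)(C)C | starting material
10 | lithium acetylide of 9 | [Li]C#CCO[Si](C)(C)C(C)(C)C | intermediate
11 | methyl 4-[(tert-butyldimethylsilyl)oxy]but-2-ynoate | COC(=O)C#CCO[Si](C)(C)C(C)(C)C | intermediate
12 | alkyllithium from 8 | [Li]CC/C=C(\C)C[C@H]1COC(c2ccc(OC)cc2)O1 | intermediate
13 | alkylcopper from 12 | [Cu]CC/C=C(\C)C[C@H]1COC(c2ccc(OC)cc2)O1 | intermediate
14 | alkenylcopper adduct (copper cis to the new chain) | COC(=O)/C([Cu])=C(\CO[Si](C)(C)C(C)(C)C)CC/C=C(\C)C[C@H]1COC(c2ccc(OC)cc2)O1 | intermediate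
15 | methyl (2Z,6E)-3-{[(tert-butyldimethylsilyl)oxy]methyl}-8-[(4S)-2-(4-methoxyphenyl)-1,3-dioxolan-4-yl]-7-methylocta-2,6-dienoate | COC(=O)/C=C(\CO[Si](C)(C)C(C)(C)C)CC/C=C(\C)C[C@H]1COC(c2ccc(OC)cc2)O1 | intermediate
16 | (2Z,6E,9S)-3-{[(tert-butyldimethylsilyl)oxy]methyl}-9-[(4-methoxybenzyl)oxy]-7-methyldeca-2,6-diene-1,10-diol | OC/C=C(\CO[Si](C)(C)C(C)(C)C)CC/C=C(\C)C[C@H](OCc1ccc(OC)cc1)CO | intermediate
17 | (2Z,6E,9S)-3-{[(tert-butyldimethylsilyl)oxy]methyl}-9-[(4-methoxybenzyl)oxy]-7-methyldeca-2,6-dienedial | O=C/C=C(\CO[Si](C)(C)C(C)(C)C)CC/C=C(\C)C[C@H](OCc1ccc(OC)cc1)C=O | intermediate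
18 | methyl (4S,6E,10Z)-10-{[(tert-butyldimethylsilyl)oxy]methyl}-3-hydroxy-4-[(4-methoxybenzyl)oxy]-6-methyl-2-methylidene-12-oxododeca-6,10-dienoate (both C3 epimers) | O=C/C=C(\CO[Si](C)(C)C(C)(C)C)CC/C=C(\C)C[C@H](OCc1ccc(OC)cc1)C(O)C(=C)C(=O)OC | intermediate
19 | alkoxy(dimethyl)sulfonium bromide of 18 | O=C/C=C(\CO[Si](C)(C)C(C)(C)C)CC/C=C(\C)C[C@H](OCc1ccc(OC)cc1)C(O[S+](C)C)C(=C)C(=O)OC.[Br-] | intermediate
20 | methyl (2Z,4S,6E,10Z)-2-(bromomethyl)-10-{[(tert-butyldimethylsilyl)oxy]methyl}-4-[(4-methoxybenzyl)oxy]-6-methyl-12-oxododeca-2,6,10-trienoate | O=C/C=C(\CO[Si](C)(C)C(C)(C)C)CC/C=C(\C)C[C@H](OCc1ccc(OC)cc1)/C=C(\CBr)C(=O)OC | intermediate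
21 | 2-(methoxycarbonyl)allylchromium dichloride from 20 | O=C/C=C(\CO[Si](C)(C)C(C)(C)C)CC/C=C(\C)C[C@H](OCc1ccc(OC)cc1)/C=C(\C[Cr](Cl)Cl)C(=O)OC | intermediate
22 | methyl 6α-hydroxy-8α-[(4-methoxybenzyl)oxy]-15-[(tert-butyldimethylsilyl)oxy]germacra-1(10)E,4Z,11(13)-trien-12-oate (H7α; present as its chromium alkoxide) | C/C1=C\CC/C(CO[Si](C)(C)C(C)(C)C)=C/[C@@H](O)[C@H](C(=C)C(=O)OC)[C@@H](OCc2ccc(OC)cc2)C1 | intermediate
23 | 8α-[(4-methoxybenzyl)oxy]-15-[(tert-butyldimethylsilyl)oxy]germacra-1(10)E,4Z,11(13)-trien-6α,12-olide (6R,7R,8S) | C/C1=C\CC/C(CO[Si](C)(C)C(C)(C)C)=C/[C@H]2OC(=O)C(=C)[C@@H]2[C@@H](OCc2ccc(OC)cc2)C1 | intermediate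
24 | 8α-[(4-methoxybenzyl)oxy]-15-[(tert-butyldimethylsilyl)oxy]elema-1,3,11(13)-trien-6α,12-olide (5R,6R,7R,8S,10S) | C=C[C@]1(C)C[C@H](OCc2ccc(OC)cc2)[C@H]2C(=C)C(=O)O[C@@H]2[C@H]1C(=C)CO[Si](C)(C)C(C)(C)C | intermediate
25 | 15-[(tert-butyldimethylsilyl)oxy]-8α-hydroxyelema-1,3,11(13)-trien-6α,12-olide | C=C[C@]1(C)C[C@H](O)[C@H]2C(=C)C(=O)O[C@@H]2[C@H]1C(=C)CO[Si](C)(C)C(C)(C)C | intermediate
26 | methyl (R)-3-hydroxy-2-methylpropanoate | COC(=O)[C@H](C)CO | starting material
27 | methyl (R)-3-[(tert-butyldimethylsilyl)oxy]-2-methylpropanoate | COC(=O)[C@H](C)CO[Si](C)(C)C(C)(C)C | intermediate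
28 | (R)-3-[(tert-butyldimethylsilyl)oxy]-2-methylpropanoic acid | OC(=O)[C@H](C)CO[Si](C)(C)C(C)(C)C | intermediate
29 | mixed anhydride of 28 with 2,4,6-trichlorobenzoic acid | O=C(OC(=O)[C@H](C)CO[Si](C)(C)C(C)(C)C)c1c(Cl)cc(Cl)cc1Cl | intermediate
30 | 15-[(tert-butyldimethylsilyl)oxy]-8α-{[(2R)-3-[(tert-butyldimethylsilyl)oxy]-2-methylpropanoyl]oxy}elema-1,3,11(13)-trien-6α,12-olide | C=C[C@]1(C)C[C@H](OC(=O)[C@H](C)CO[Si](C)(C)C(C)(C)C)[C@H]2C(=C)C(=O)O[C@@H]2[C@H]1C(=C)CO[Si](C)(C)C(C)(C)C | intermediate
31 | (3aR,4S,6S,7R,7aR)-6-ethenyl-7-(3-hydroxyprop-1-en-2-yl)-6-methyl-3-methylidene-2-oxooctahydro-1-benzofuran-4-yl (2R)-3-hydroxy-2-methylpropanoate | C=C[C@]1(C)C[C@H](OC(=O)[C@H](C)CO)[C@H]2C(=C)C(=O)O[C@@H]2[C@H]1C(=C)CO | target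

**Step count and risks**

Total steps: 18. Longest linear sequence: 15 (steps 1–5, 7–14, 17, 18).

Most likely to fail, first: step 12. The ring closure may lose to intermolecular coupling, the allylchromium may expel the C8 ether by 1,4-elimination, or the aldehyde may be attacked with the wrong facial sense relative to C8. The fallback sets out from 18 and changes the nucleophile from a stoichiometric organochromium made from a bromide to a catalytic umpolung of an allylic acetate. Alcohol 18 is acetylated (Ac2O, pyridine, DMAP) to the Morita–Baylis–Hillman acetate F1. Treatment of F1 with Pd(PPh3)4 (zerovalent palladium, 5 mol %) and Et2Zn in THF at high dilution should give the 2-(methoxycarbonyl)allyl palladium complex, which is transmetalated to a nucleophilic allylzinc. This adds to the C6 aldehyde through a different, zinc-centred transition state to give hydroxy ester 22, which lactonises. The fallback comes back to the route at 23.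

Second: step 13. Conversion may stay incomplete if the sigmatropic equilibrium is not far enough on the six-ring side, and the methylene lactone may oligomerise by a radical path at the temperature needed. The fallback sets out from 23 and changes the oxidation level at C15, so that an acceptor on C4 (position 2 of the hexadiene, a radical-stabilising position) lowers the barrier. Desilylation (Bu4NF/AcOH, THF, 0 °C) gives the 15-hydroxy germacranolide F2, and MnO2 in CH2Cl2 gives the 15-oxo germacranolide F3. Heating F3 in toluene near 100 °C should give the 15-oxo elemanolide F4, in which the aldehyde remains conjugated as a 2-substituted acrolein. Reduction with NaBH4/CeCl3 (MeOH, −78 °C) selects the aldehyde over the methylene lactone and gives the 15-hydroxy elemanolide F5. Silylation (TBSCl, imidazole) brings the fallback back to the route at 24.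

Third: step 10. The amine-catalysed addition is slow, and during that time DABCO may isomerise the enal by reversible conjugate addition or epimerise the α-alkoxy aldehyde. The fallback sets out from 17 and replaces the catalytic equilibrium process by a stoichiometric vinylmetal addition without amine. Methyl propiolate is hydroaluminated with i-Bu2AlH/HMPA (THF, 0 °C) to the α-(methoxycarbonyl)vinyl alane F6. F6 is added to 17 at −78 °C, where the chelating α-alkoxy aldehyde should react before the hindered enal. The fallback comes back to the route at 18.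

**Further compounds**

F1 | step 12 | methyl (4S,6E,10Z)-3-acetoxy-10-{[(tert-butyldimethylsilyl)oxy]methyl}-4-[(4-methoxybenzyl)oxy]-6-methyl-2-methylidene-12-oxododeca-6,10-dienoate | O=C/C=C(\CO[Si](C)(C)C(C)(C)C)CC/C=C(\C)C[C@H](OCc1ccc(OC)cc1)C(OC(C)=O)C(=C)C(=O)OC
F2 | step 13 | 15-hydroxy-8α-[(4-methoxybenzyl)oxy]germacra-1(10)E,4Z,11(13)-trien-6α,12-olide | C/C1=C\CC/C(CO)=C/[C@H]2OC(=O)C(=C)[C@@H]2[C@@H](OCc2ccc(OC)cc2)C1
F3 | step 13 | 8α-[(4-methoxybenzyl)oxy]-15-oxogermacra-1(10)E,4Z,11(13)-trien-6α,12-olide | C/C1=C\CC/C(C=O)=C/[C@H]2OC(=O)C(=C)[C@@H]2[C@@H](OCc2ccc(OC)cc2)C1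
F4 | step 13 | 8α-[(4-methoxybenzyl)oxy]-15-oxoelema-1,3,11(13)-trien-6α,12-olide | C=C[C@]1(C)C[C@H](OCc2ccc(OC)cc2)[C@H]2C(=C)C(=O)O[C@@H]2[C@H]1C(=C)C=O
F5 | step 13 | 15-hydroxy-8α-[(4-methoxybenzyl)oxy]elema-1,3,11(13)-trien-6α,12-olide | C=C[C@]1(C)C[C@H](OCc2ccc(OC)cc2)[C@H]2C(=C)C(=O)O[C@@H]2[C@H]1C(=C)CO
F6 | step 10 | methyl 2-[bis(2-methylpropyl)alumanyl]prop-2-enoate | C=C([Al](CC(C)C)CC(C)C)C(=O)OC
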